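**Strategy.** Everything rests on the acidity the lone stereocentre acquires one oxidation level up. C2 of the propan-1-one chain, which holds the ether oxygen of the guaiacyl ring, lies between the C=O attached to the syringyl ring and the CH2OH carbon, so with an ester in place of CH2OH it is a rapidly epimerizing β-keto ester α-carbon. The chain is cut at the C1–C2 bond (aryloxyacetate enolate plus syringoyl chloride). Transfer hydrogenation of the racemic keto ester by RuCl(p-cymene)[(S,S)-TsDPEN] under dynamic kinetic resolution reduces the aryl ketone and drives C2 into one configuration in a single operation. Ester reduction freezes that centre; neutral reoxidation of the relay carbinol and desilylation finish.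

Key step: step 6

Remark: the (S,S) ligand is assigned to the 2S,3R product from the usual aryl ketone model combined with the syn preference of α-alkoxy β-keto esters; the configuration is to be verified on 12 or 13, and RuCl(p-cymene)[(R,R)-TsDPEN] is to be used should the sense prove opposite.

Step 1
Reactants: 1 dihydroconiferyl alcohol (4-(3-hydroxypropyl)-2-methoxyphenol); 2 ethyl bromoacetate
Product: 3 ethyl 2-[4-(3-hydroxypropyl)-2-methoxyphenoxy]acetate
Conditions: K2CO3 (1.5 equiv), acetone, reflux
Reagents that add atoms: none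
Why: Williamson ether synthesis in which carbonate deprotonates only the phenol, far more acidic than the aliphatic alcohol, so the phenoxide alone displaces bromide from the activated α-bromo ester.

Step 2
Reactants: 3 ethyl 2-[4-(3-hydroxypropyl)-2-methoxyphenoxy]acetate
Product: 4 ethyl 2-[4-[3-(tert-butyldimethylsilyloxy)propyl]-2-methoxyphenoxy]acetate (fragment 1)
Conditions: TBSCl, imidazole, DMF, 0 °C → rt
Reagents that add atoms: tert-butyldimethylsilyl chloride, CC(C)(C)[Si](C)(C)Cl
Why: Imidazole-promoted silyl ether formation on the only free hydroxyl masks the primary alcohol against the amide base and the acid chloride of the coupling step.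

Step 3
Reactants: 5 syringic acid (4-hydroxy-3,5-dimethoxybenzoic acid)
Product: 7 3,5-dimethoxy-4-(triisopropylsilyloxy)benzoic acid, via bis-silylated silyl ester 6 (not isolated)
Conditions: TIPSCl (2.4 equiv), imidazole, DMAP (cat.), DMF, 40 °C; then K2CO3, MeOH/THF/H2O, rt; aq. citric acid to pH 4
Reagents that add atoms: triisopropylsilyl chloride, CC(C)[Si](Cl)(C(C)C)C(C)C
Why: Exhaustive silylation followed by selective silyl ester solvolysis, since the silyl ester is cleaved by mild aqueous carbonate while the hindered aryl triisopropylsilyl ether flanked by two methoxy groups is left intact.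

Step 4
Reactants: 7 3,5-dimethoxy-4-(triisopropylsilyloxy)benzoic acid
Product: 8 3,5-dimethoxy-4-(triisopropylsilyloxy)benzoyl chloride (fragment 2)
Conditions: (COCl)2 (1.3 equiv), DMF (cat.), CH2Cl2, 0 °C → rt; evaporate, use crude
Reagents that add atoms: oxalyl chloride, ClC(=O)C(=O)Cl
Why: Acid chloride formation through the Vilsmeier-type chloroiminium from oxalyl chloride and catalytic DMF gives only volatile by-products, and the bulky aryl silyl ether tolerates the anhydrous HCl released.

Step 5
Reactants: 4 ethyl 2-[4-[3-(tert-butyldimethylsilyloxy)propyl]-2-methoxyphenoxy]acetate; 8 3,5-dimethoxy-4-(triisopropylsilyloxy)benzoyl chloride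
Product: 11 racemic ethyl 2-[4-[3-(tert-butyldimethylsilyloxy)propyl]-2-methoxyphenoxy]-3-[3,5-dimethoxy-4-(triisopropylsilyloxy)phenyl]-3-oxopropanoate, via ester lithium enolate 9 (not isolated), via keto ester lithium enolate 10 (not isolated)
Conditions: 4, LiN(SiMe3)2 (2.2 equiv), THF, −78 °C; then 8 (1.05 equiv), −78 → −40 °C; AcOH quench at −78 °C
Reagents that add atoms: none
Why: Crossed Claisen condensation in which the preformed lithium enolate 9 is C-acylated by the non-enolizable aroyl chloride 8, and the second equivalent of LiN(SiMe3)2 converts the more acidic product at once into its enolate 10, which prevents both proton transfer to unreacted 9 and a second acylation until the acetic acid quench releases 11.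

Step 6
Reactants: 11 racemic ethyl 2-[4-[3-(tert-butyldimethylsilyloxy)propyl]-2-methoxyphenoxy]-3-[3,5-dimethoxy-4-(triisopropylsilyloxy)phenyl]-3-oxopropanoate
Product: 12 ethyl (2S,3R)-2-[4-[3-(tert-butyldimethylsilyloxy)propyl]-2-methoxyphenoxy]-3-hydroxy-3-[3,5-dimethoxy-4-(triisopropylsilyloxy)phenyl]propanoate (syn)
Conditions: RuCl(p-cymene)[(S,S)-TsDPEN] (2 mol %), HCO2H/Et3N (5:2), CH2Cl2, 30 °C
Reagents that add atoms: none
Why: RuCl(p-cymene)[(S,S)-TsDPEN] (divalent ruthenium) is converted by Et3N and formic acid into RuH(p-cymene)[(S,S)-TsDPEN], whose Ru–H and N–H transfer hydride to the ketone carbon and a proton to the ketone oxygen of 11 through a six-membered outer-sphere transition state, so that one C–H bond forms at C3 and CO2 is released. The closest known reaction type is Noyori-type asymmetric transfer hydrogenation with dynamic kinetic resolution of α-alkoxy and α-amido β-keto esters, and no ring is closed. The C3 carbinol centre (R) is set by the ligand, which seats the trioxygenated aryl ring under the p-cymene ligand as for simple aryl ketones, and the C2 centre (S) is set by substrate matching, because only the enantiomer of 11 whose reduction leads to the syn product fits that transition state. The step needs high enantioselectivity together with high syn selectivity, since C3 is later erased and the diastereomer ratio therefore becomes the enantiopurity of C2. Both are secured by the position of C2 between the ketone and ester carbonyls with the aryloxy substituent on top, which lets Et3N interconvert the two enantiomers of 11 through the enol much faster than the mismatched one is reduced.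

Step 7
Reactants: 12 ethyl (2S,3R)-2-[4-[3-(tert-butyldimethylsilyloxy)propyl]-2-methoxyphenoxy]-3-hydroxy-3-[3,5-dimethoxy-4-(triisopropylsilyloxy)phenyl]propanoate
Product: 13 (1R,2R)-2-[4-[3-(tert-butyldimethylsilyloxy)propyl]-2-methoxyphenoxy]-1-[3,5-dimethoxy-4-(triisopropylsilyloxy)phenyl]propane-1,3-diol
Conditions: LiBH4 (2.5 equiv), MeOH (1 equiv), THF, 0 °C → rt
Reagents that add atoms: none
Why: LiBH4 reduction of the α-aryloxy ester to the primary alcohol runs under mild, weakly basic conditions that leave the silyl ethers and the C2 configuration untouched, and once the ester has gone C2 is no longer acidic.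

Step 8
Reactants: 13 (1R,2R)-2-[4-[3-(tert-butyldimethylsilyloxy)propyl]-2-methoxyphenoxy]-1-[3,5-dimethoxy-4-(triisopropylsilyloxy)phenyl]propane-1,3-diol
Product: 14 (1R,2R)-3-(tert-butyldimethylsilyloxy)-2-[4-[3-(tert-butyldimethylsilyloxy)propyl]-2-methoxyphenoxy]-1-[3,5-dimethoxy-4-(triisopropylsilyloxy)phenyl]propan-1-ol
Conditions: TBSCl (1.05 equiv), imidazole, CH2Cl2, −20 → 0 °C
Reagents that add atoms: tert-butyldimethylsilyl chloride, CC(C)(C)[Si](C)(C)Cl
Why: Sterically controlled monosilylation, in which the unhindered primary hydroxyl reacts much faster than the secondary benzylic hydroxyl wedged between the aryl ring and the aryloxy-bearing carbon.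

Step 9
Reactants: 14 (1R,2R)-3-(tert-butyldimethylsilyloxy)-2-[4-[3-(tert-butyldimethylsilyloxy)propyl]-2-methoxyphenoxy]-1-[3,5-dimethoxy-4-(triisopropylsilyloxy)phenyl]propan-1-ol
Product: 15 (2R)-3-(tert-butyldimethylsilyloxy)-2-[4-[3-(tert-butyldimethylsilyloxy)propyl]-2-methoxyphenoxy]-1-[3,5-dimethoxy-4-(triisopropylsilyloxy)phenyl]propan-1-one
Conditions: Dess–Martin periodinane (1.3 equiv), NaHCO3 (5 equiv), CH2Cl2, 0 °C → rt
Reagents that add atoms: none
Why: Dess–Martin oxidation turns the secondary benzylic alcohol into the aryl ketone under bicarbonate buffering, so the newly acidic C2–H next to the carbonyl should not meet a base or acid strong enough to enolize it or to eliminate the β-silyloxy group.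

Step 10
Reactants: 15 (2R)-3-(tert-butyldimethylsilyloxy)-2-[4-[3-(tert-butyldimethylsilyloxy)propyl]-2-methoxyphenoxy]-1-[3,5-dimethoxy-4-(triisopropylsilyloxy)phenyl]propan-1-one
Product: 16 (2R)-3-hydroxy-1-(4-hydroxy-3,5-dimethoxyphenyl)-2-[4-(3-hydroxypropyl)-2-methoxyphenoxy]propan-1-one (CNP0283847.2)
Conditions: TBAF (4 equiv), AcOH (4.4 equiv), THF, 0 °C → rt; pH 6 phosphate buffer work-up; short chromatography on neutral silica
Reagents that add atoms: none
Why: Fluoride-mediated desilylation buffered with acetic acid cleaves the two alkyl tert-butyldimethylsilyl ethers and the aryl triisopropylsilyl ether (a good leaving phenoxide because of the para acyl group) while every alkoxide or phenoxide released is protonated at once, so the medium should stay too weakly basic to epimerize C2, to eliminate the primary hydroxyl or to cause retro-aldol cleavage.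

**Compound list**

1 | dihydroconiferyl alcohol, 4-(3-hydroxypropyl)-2-methoxyphenol | COc1cc(CCCO)ccc1O | starting material
2 | ethyl bromoacetate | CCOC(=O)CBr | starting material
3 | ethyl 2-[4-(3-hydroxypropyl)-2-methoxyphenoxy]acetate | CCOC(=O)COc1ccc(CCCO)cc1OC | intermediate
4 | ethyl 2-[4-[3-(tert-butyldimethylsilyloxy)propyl]-2-methoxyphenoxy]acetate (fragment 1) | CCOC(=O)COc1ccc(CCCO[Si](C)(C)C(C)(C)C)cc1OC | intermediate
5 | syringic acid, 4-hydroxy-3,5-dimethoxybenzoic acid | COc1cc(C(=O)O)cc(OC)c1O | starting material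
6 | triisopropylsilyl 3,5-dimethoxy-4-(triisopropylsilyloxy)benzoate (not isolated) | COc1cc(C(=O)O[Si](C(C)C)(C(C)C)C(C)C)cc(OC)c1O[Si](C(C)C)(C(C)C)C(C)C | intermediate
7 | 3,5-dimethoxy-4-(triisopropylsilyloxy)benzoic acid | COc1cc(C(=O)O)cc(OC)c1O[Si](C(C)C)(C(C)C)C(C)C | intermediate
8 | 3,5-dimethoxy-4-(triisopropylsilyloxy)benzoyl chloride (fragment 2) | COc1cc(C(=O)Cl)cc(OC)c1O[Si](C(C)C)(C(C)C)C(C)C | intermediate
9 | lithium enolate of ester 4 (not isolated) | CCOC(O[Li])=COc1ccc(CCCO[Si](C)(C)C(C)(C)C)cc1OC | intermediate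
10 | lithium enolate of keto ester 11 (not isolated) | CCOC(=O)C(Oc1ccc(CCCO[Si](C)(C)C(C)(C)C)cc1OC)=C(O[Li])c1cc(OC)c(O[Si](C(C)C)(C(C)C)C(C)C)c(OC)c1 | intermediate
11 | racemic ethyl 2-[4-[3-(tert-butyldimethylsilyloxy)propyl]-2-methoxyphenoxy]-3-[3,5-dimethoxy-4-(triisopropylsilyloxy)phenyl]-3-oxopropanoate | CCOC(=O)C(Oc1ccc(CCCO[Si](C)(C)C(C)(C)C)cc1OC)C(=O)c1cc(OC)c(O[Si](C(C)C)(C(C)C)C(C)C)c(OC)c1 | intermediate
12 | ethyl (2S,3R)-2-[4-[3-(tert-butyldimethylsilyloxy)propyl]-2-methoxyphenoxy]-3-hydroxy-3-[3,5-dimethoxy-4-(triisopropylsilyloxy)phenyl]propanoate | COc1cc(CCCO[Si](C)(C)C(C)(C)C)ccc1O[C@H](C(=O)OCC)[C@H](O)c1cc(OC)c(O[Si](C(C)C)(C(C)C)C(C)C)c(OC)c1 | intermediate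
13 | (1R,2R)-2-[4-[3-(tert-butyldimethylsilyloxy)propyl]-2-methoxyphenoxy]-1-[3,5-dimethoxy-4-(triisopropylsilyloxy)phenyl]propane-1,3-diol | COc1cc(CCCO[Si](C)(C)C(C)(C)C)ccc1O[C@H](CO)[C@H](O)c1cc(OC)c(O[Si](C(C)C)(C(C)C)C(C)C)c(OC)c1 | intermediate
14 | (1R,2R)-3-(tert-butyldimethylsilyloxy)-2-[4-[3-(tert-butyldimethylsilyloxy)propyl]-2-methoxyphenoxy]-1-[3,5-dimethoxy-4-(triisopropylsilyloxy)phenyl]propan-1-ol | COc1cc(CCCO[Si](C)(C)C(C)(C)C)ccc1O[C@H](CO[Si](C)(C)C(C)(C)C)[C@H](O)c1cc(OC)c(O[Si](C(C)C)(C(C)C)C(C)C)c(OC)c1 | intermediate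
15 | (2R)-3-(tert-butyldimethylsilyloxy)-2-[4-[3-(tert-butyldimethylsilyloxy)propyl]-2-methoxyphenoxy]-1-[3,5-dimethoxy-4-(triisopropylsilyloxy)phenyl]propan-1-one | COc1cc(CCCO[Si](C)(C)C(C)(C)C)ccc1O[C@H](CO[Si](C)(C)C(C)(C)C)C(=O)c1cc(OC)c(O[Si](C(C)C)(C(C)C)C(C)C)c(OC)c1 | intermediate
16 | (2R)-3-hydroxy-1-(4-hydroxy-3,5-dimethoxyphenyl)-2-[4-(3-hydroxypropyl)-2-methoxyphenoxy]propan-1-one, CNP0283847.2 | COc1cc(CCCO)ccc1O[C@H](CO)C(=O)c1cc(OC)c(O)c(OC)c1 | target

**Totals**

Total step count: 10. Longest linear sequence: 8 steps (steps 1, 2, 5, 6, 7, 8, 9, 10 from 1; equally steps 3, 4, 5 to 10 from 5).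

**Steps most likely to fail**

Step 6. Stereocontrol may erode if enolization of 11 does not outpace hydride transfer or if the catalyst reads the hindered, electron-rich aryl ketone poorly. The reduction may stall, and the sense of induction may differ from the model. The fallback replaces catalyst control by an auxiliary-controlled syn aldol, sets out from 4 and returns at 13.
- Ester 4 is saponified (LiOH, THF/H2O) to 2-[4-[3-(tert-butyldimethylsilyloxy)propyl]-2-methoxyphenoxy]acetic acid F1.
- F1 is activated with pivaloyl chloride and Et3N as the mixed pivalic anhydride F2, which acylates (S)-4-benzyl-2-oxazolidinone in the presence of LiCl to give the N-(aryloxyacetyl)oxazolidinone F3.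
- Commercial syringaldehyde is silylated (TIPSCl, imidazole, DMF) to 3,5-dimethoxy-4-(triisopropylsilyloxy)benzaldehyde F4.
- Soft enolization of F3 (Bu2BOTf, iPr2NEt, CH2Cl2, −78 °C) should give the Z dibutylboron enolate F5, which adds to F4 in an Evans syn aldol reaction.
- Hydrolytic work-up should give the (4S)-3-[(2S,3R)-2-aryloxy-3-aryl-3-hydroxypropanoyl]oxazolidinone F6; the (S)-benzyl auxiliary fixes the same C2 and C3 configurations as in 12.
- LiBH4 (THF, one equivalent of water, 0 °C) removes the auxiliary reductively and delivers diol 13 directly.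

Step 5. The acid chloride may be diverted by O-acylation of the enolate, by double acylation or by reaction with the amide base, and the ester may self-condense. The fallback forms the same C–C bond by aldol addition followed by oxidation, sets out from 4 and returns at 11. Enolate 9 (LiN(SiMe3)2, THF, −78 °C) is added to the aldehyde F4, prepared as in the fallback above, to give the racemic ethyl 2-aryloxy-3-aryl-3-hydroxypropanoate F7 as a diastereomer mixture. Oxidation with Dess–Martin periodinane (NaHCO3, CH2Cl2) gives keto ester 11. Neither the relative nor the absolute configuration of F7 matters, since both are erased.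

Step 10. Fluoride treatment of the α-aryloxy β-hydroxy ketone may cause epimerization at C2, β-elimination of the primary hydroxyl or retro-aldol loss of formaldehyde, and cleavage of the hindered aryl silyl ether may be incomplete. The fallback moves the desilylation ahead of the oxidation, sets out from 13 and returns at 16. Diol 13, which has no labile centre, is desilylated (TBAF, THF, rt) to (1R,2R)-1-(4-hydroxy-3,5-dimethoxyphenyl)-2-[4-(3-hydroxypropyl)-2-methoxyphenoxy]propane-1,3-diol F8. The benzylic carbinol para to the free phenol is then dehydrogenated with DDQ (1.05 equiv, dioxane, rt), a reaction specific for p-hydroxybenzylic alcohols that should leave both primary alcohols alone. This gives 16 without the ketone ever meeting fluoride or base.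

**Further compounds**

F1 | step 6 | 2-[4-[3-(tert-butyldimethylsilyloxy)propyl]-2-methoxyphenoxy]acetic acid | OC(=O)COc1ccc(CCCO[Si](C)(C)C(C)(C)C)cc1OC
F2 | step 6 | mixed pivalic anhydride of acid F1 (not isolated) | CC(C)(C)C(=O)OC(=O)COc1ccc(CCCO[Si](C)(C)C(C)(C)C)cc1OC
F3 | step 6 | (4S)-4-benzyl-3-[2-[4-[3-(tert-butyldimethylsilyloxy)propyl]-2-methoxyphenoxy]acetyl]oxazolidin-2-one | O=C(COc1ccc(CCCO[Si](C)(C)C(C)(C)C)cc1OC)N1[C@@H](Cc2ccccc2)COC1=O
F4 | step 6 | 3,5-dimethoxy-4-(triisopropylsilyloxy)benzaldehyde | COc1cc(C=O)cc(OC)c1O[Si](C(C)C)(C(C)C)C(C)C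
F5 | step 6 | Z dibutylboron enolate of F3 (not isolated) | CCCCB(CCCC)O/C(=C\Oc1ccc(CCCO[Si](C)(C)C(C)(C)C)cc1OC)N1[C@@H](Cc2ccccc2)COC1=O
F6 | step 6 | (4S)-4-benzyl-3-[(2S,3R)-2-[4-[3-(tert-butyldimethylsilyloxy)propyl]-2-methoxyphenoxy]-3-hydroxy-3-[3,5-dimethoxy-4-(triisopropylsilyloxy)phenyl]propanoyl]oxazolidin-2-one | COc1cc(CCCO[Si](C)(C)C(C)(C)C)ccc1O[C@H](C(=O)N1[C@@H](Cc2ccccc2)COC1=O)[C@H](O)c1cc(OC)c(O[Si](C(C)C)(C(C)C)C(C)C)c(OC)c1
F7 | step 5 | racemic ethyl 2-[4-[3-(tert-butyldimethylsilyloxy)propyl]-2-methoxyphenoxy]-3-hydroxy-3-[3,5-dimethoxy-4-(triisopropylsilyloxy)phenyl]propanoate (diastereomer mixture) | CCOC(=O)C(Oc1ccc(CCCO[Si](C)(C)C(C)(C)C)cc1OC)C(O)c1cc(OC)c(O[Si](C(C)C)(C(C)C)C(C)C)c(OC)c1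
F8 | step 10 | (1R,2R)-1-(4-hydroxy-3,5-dimethoxyphenyl)-2-[4-(3-hydroxypropyl)-2-methoxyphenoxy]propane-1,3-diol | COc1cc(CCCO)ccc1O[C@H](CO)[C@H](O)c1cc(OC)c(O)c(OC)c1
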